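**Retrosynthetic overview**

1. The C6–O acyl bond is cut last: target ⇒ silyl-protected dauc-8(14)-ene-4β,6α,9α-triol core 25 + protected vanillic acid 28.
2. The seven-membered ring (C1–C5–C6–C7–C8–C9–C10) is formed second, at C6–C7, by a type 2 carbonyl-ene closure of a C6 aldehyde onto the isopropenyl group of an (S)-C9 carbinol. C6 is then fixed by oxidation and reduction directed by the C4 hydroxyl.
3. The C4 carbinol and C5 methine come from the tetrasubstituted C4=C5 allylic alcohol by face-selective epoxidation and hydride opening at C5. The isopropyl group enters by enol triflate/cuprate coupling at the C4 ketone.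
4. The five-membered ring (C1–C2–C3–C4–C5) is formed first. The strategy rests on quaternary C1, which carries the C15 methyl, the C2–C3 arm and the C10–C9 arm and is the C3 methine of (S)-citronellol. The C1–C5 bond is made by rhodium-carbenoid insertion into that C–H bond with retention.
5. The diazo precursor comes from (S)-citronellol by silylation, ozonolysis, Roskamp homologation with methyl diazoacetate and diazo transfer.

Key step: step 5

Remark: locants C1–C15 are those of the daucane skeleton (C1 quaternary carbon with the C15 methyl, C4 isopropyl carbinol, C5 ring-fusion CH, C6 acyloxy carbon, C8 methylidene carbon, C9 carbinol); β is the face of the C15 methyl; TBS = tert-butyldimethylsilyl; the enolisable C5 centre of 8 is drawn as its expected more stable epimer.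

**Route**

Step 1
Reactants: 1 (S)-citronellol
Product: 2 (S)-citronellol TBS ether
Conditions: TBSCl, imidazole, DMF, rt
Reagents that add atoms: tert-butyldimethylsilyl chloride, CC(C)(C)[Si](C)(C)Cl
Why: Imidazole-promoted silylation of the primary alcohol masks the future C9 oxygen through the diazo and carbenoid chemistry without touching the stereocentre.

Step 2
Reactants: 2 (S)-citronellol TBS ether
Product: 4 (S)-6-(tert-butyldimethylsilyloxy)-4-methylhexanal, via ozonide 3 (not isolated)
Conditions: O3, CH2Cl2, −78 °C; then PPh3, −78 °C → rt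
Reagents that add atoms: ozone, [O-][O+]=O
Why: Ozonolysis of the trisubstituted alkene with reductive work-up cleaves off acetone and should give the aldehyde whose carbon becomes C4, the silyl ether and the remote stereocentre being inert.

Step 3
Reactants: 4 (S)-6-(tert-butyldimethylsilyloxy)-4-methylhexanal; 5 methyl diazoacetate
Product: 6 methyl (S)-8-(tert-butyldimethylsilyloxy)-6-methyl-3-oxooctanoate
Conditions: SnCl2 (10 mol %), CH2Cl2, rt
Reagents that add atoms: none
Why: Roskamp homologation, in which SnCl2-catalysed addition of the diazoacetate to the aldehyde and 1,2-hydride shift with loss of N2 should give the β-keto ester directly, adding C5 and C6.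

Step 4
Reactants: 6 methyl (S)-8-(tert-butyldimethylsilyloxy)-6-methyl-3-oxooctanoate
Product: 7 methyl (S)-8-(tert-butyldimethylsilyloxy)-2-diazo-6-methyl-3-oxooctanoate
Conditions: 4-acetamidobenzenesulfonyl azide, Et3N, MeCN, 0 °C → rt
Reagents that add atoms: 4-acetamidobenzenesulfonyl azide, CC(=O)Nc1ccc(cc1)S(=O)(=O)N=[N+]=[N-]
Why: Regitz diazo transfer to the doubly activated methylene of the β-keto ester, under mild base that leaves the silyl ether and the stereocentre untouched.

Step 5
Reactants: 7 methyl (S)-8-(tert-butyldimethylsilyloxy)-2-diazo-6-methyl-3-oxooctanoate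
Product: 8 methyl (1R,5R)-5-[2-(tert-butyldimethylsilyloxy)ethyl]-5-methyl-2-oxocyclopentane-1-carboxylate
Conditions: Rh2(OAc)4 (1 mol %), CH2Cl2, rt
Reagents that add atoms: none
Why: Rh2(OAc)4 decomposes the diazo group with loss of N2 to an electrophilic rhodium carbenoid at C5, which inserts into the tertiary C1–H bond through a concerted three-centre transition state and so forms the C1–C5 bond. The closest known reaction type is the dirhodium-catalysed intramolecular C–H insertion of α-diazo-β-keto esters to 2-oxocyclopentanecarboxylates. The five-membered ring C1–C2–C3–C4–C5 closes in the 1,5 insertion mode, the carbenoid carbon and the methine being held apart by the C2–C3–C4 tether. C1 is formed with retention because the C–H bond is replaced from the front, so the (S)-methine of citronellol becomes the (R)-quaternary centre, while C5 arises as the more stable epimer of an enolisable β-keto ester and is erased in step 6. The step needs insertion at the C1 methine and not six-membered insertion into the C10 methylene or attack on the silyl ether oxygen, and the preference for five-membered closure together with the higher reactivity of the electron-rich tertiary C–H bond should secure this.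

Step 6
Reactants: 8 methyl (1R,5R)-5-[2-(tert-butyldimethylsilyloxy)ethyl]-5-methyl-2-oxocyclopentane-1-carboxylate
Product: 9 methyl (R)-5-[2-(tert-butyldimethylsilyloxy)ethyl]-5-methyl-2-(trifluoromethylsulfonyloxy)cyclopent-1-ene-1-carboxylate
Conditions: Tf2O, i-Pr2NEt, CH2Cl2, −78 °C
Reagents that add atoms: trifluoromethanesulfonic anhydride, O=S(=O)(OS(=O)(=O)C(F)(F)F)C(F)(F)F
Why: Amine-promoted enolisation of the β-keto ester toward C5 and O-triflation should give the enol triflate, which removes the labile C5 centre and activates C4 for carbon–carbon coupling.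

Step 7
Reactants: 9 enol triflate; 10 isopropylmagnesium chloride
Product: 11 methyl (R)-5-[2-(tert-butyldimethylsilyloxy)ethyl]-5-methyl-2-(propan-2-yl)cyclopent-1-ene-1-carboxylate
Conditions: i-PrMgCl (2.2 equiv), CuI (1.1 equiv), THF, −78 → −30 °C; aq. NH4Cl
Reagents that add atoms: none
Why: Conjugate addition–elimination of a Gilman-type diisopropylcuprate to the β-triflyloxy enoate (cuprate coupling of an enol triflate) should install the isopropyl group at C4 without creating a stereocentre.

Step 8
Reactants: 11 isopropyl enoate silyl ether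
Product: 12 methyl (R)-5-(2-hydroxyethyl)-5-methyl-2-(propan-2-yl)cyclopent-1-ene-1-carboxylate
Conditions: camphorsulfonic acid (10 mol %), MeOH, 0 °C → rt
Reagents that add atoms: none
Why: Acid-catalysed methanolysis removes the primary silyl ether while the hindered conjugated methyl ester is inert.

Step 9
Reactants: 12 primary alcohol
Product: 13 methyl (R)-5-methyl-5-(2-oxoethyl)-2-(propan-2-yl)cyclopent-1-ene-1-carboxylate
Conditions: Dess–Martin periodinane, NaHCO3, CH2Cl2, rt
Reagents that add atoms: none
Why: Dess–Martin oxidation of the primary alcohol should give the C9 aldehyde under buffered conditions.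

Step 10
Reactants: 13 C9 aldehyde; 14 isopropenylmagnesium bromide
Product: 15 methyl (5R)-5-(2-hydroxy-3-methylbut-3-en-1-yl)-5-methyl-2-(propan-2-yl)cyclopent-1-ene-1-carboxylate (both C9 epimers)
Conditions: CH2=C(CH3)MgBr, THF, −78 °C; aq. NH4Cl
Reagents that add atoms: none
Why: Grignard addition to the aldehyde at low temperature is far faster than attack on the hindered tetrasubstituted enoate and brings in C7, C8 and C14; the C9 centre is formed without control and is reset in steps 11 and 12.

Step 11
Reactants: 15 allylic alcohol (C9 epimers)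
Product: 16 methyl (R)-5-methyl-5-(3-methyl-2-oxobut-3-en-1-yl)-2-(propan-2-yl)cyclopent-1-ene-1-carboxylate
Conditions: Dess–Martin periodinane, NaHCO3, CH2Cl2, 0 °C
Reagents that add atoms: none
Why: Dess–Martin oxidation of the secondary allylic alcohol to the isopropenyl ketone erases the uncontrolled C9 centre.

Step 12
Reactants: 16 isopropenyl ketone
Product: 17 methyl (R)-5-[(2S)-2-hydroxy-3-methylbut-3-en-1-yl]-5-methyl-2-(propan-2-yl)cyclopent-1-ene-1-carboxylate
Conditions: (R)-2-methyl-CBS-oxazaborolidine (20 mol %), catecholborane, toluene, −78 °C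
Reagents that add atoms: none
Why: Corey–Bakshi–Shibata reduction, in which the ketone binds the oxazaborolidine with the α-branched isopropenyl group as the large substituent and hydride is delivered to one carbonyl face under reagent control, should give the (S)-carbinol at C9 while the ester is not reduced.

Step 13
Reactants: 17 (S)-allylic alcohol
Product: 18 methyl (R)-5-[(2S)-2-(tert-butyldimethylsilyloxy)-3-methylbut-3-en-1-yl]-5-methyl-2-(propan-2-yl)cyclopent-1-ene-1-carboxylate
Conditions: TBSCl, imidazole, DMF, rt
Reagents that add atoms: tert-butyldimethylsilyl chloride, CC(C)(C)[Si](C)(C)Cl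
Why: Silylation of the secondary allylic alcohol ensures that the C9 oxygen neither acts as a second allylic alcohol in step 15 nor is acylated in step 22.

Step 14
Reactants: 18 silyl-protected enoate
Product: 19 [(R)-5-[(2S)-2-(tert-butyldimethylsilyloxy)-3-methylbut-3-en-1-yl]-5-methyl-2-(propan-2-yl)cyclopent-1-en-1-yl]methanol
Conditions: i-Bu2AlH (2.5 equiv), CH2Cl2, −78 → 0 °C; aq. potassium sodium tartrate
Reagents that add atoms: none
Why: 1,2-Reduction of the α,β-unsaturated ester by i-Bu2AlH should stop at the allylic alcohol and provide the C6 hydroxymethyl group that directs the epoxidation.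

Step 15
Reactants: 19 tetrasubstituted allylic alcohol
Product: 20 4β,5β-epoxy alcohol, [(1S,2R,5R)-2-[(2S)-2-(tert-butyldimethylsilyloxy)-3-methylbut-3-en-1-yl]-2-methyl-5-(propan-2-yl)-6-oxabicyclo[3.1.0]hexan-1-yl]methanol
Conditions: Ti(OiPr)4 (1.2 equiv), L-(+)-diethyl tartrate (1.4 equiv), t-BuOOH, 4 Å molecular sieves, CH2Cl2, −20 °C
Reagents that add atoms: tert-butyl hydroperoxide, CC(C)(C)OO
Why: Katsuki–Sharpless epoxidation, in which titanium binds the C6 hydroxyl and the (R,R)-tartrate delivers oxygen to the face that gives the (S)-configured hydroxymethyl-bearing carbon C5 (the 2S-type epoxy alcohol), should place the epoxide on the β face, which the substrate also favours because C1 shields the α face with its large silyloxyalkenyl arm, and the isopropenyl group, lacking a free allylic hydroxyl, is left alone.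

Step 16
Reactants: 20 4β,5β-epoxy alcohol
Product: 21 (1R,2S,3R)-3-[(2S)-2-(tert-butyldimethylsilyloxy)-3-methylbut-3-en-1-yl]-2-(hydroxymethyl)-3-methyl-1-(propan-2-yl)cyclopentan-1-ol
Conditions: NaAlH2(OCH2CH2OMe)2 (Red-Al), THF, 0 °C → rt
Reagents that add atoms: none
Why: In the Red-Al opening of a 2,3-epoxy alcohol the alkoxyaluminium hydride formed at the C6 oxygen delivers hydride intramolecularly to the proximal epoxide carbon C5 with inversion (the 1,3-diol-selective mode), so hydrogen should enter C5 on the α face and the tertiary C4 hydroxyl stays β.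

Step 17
Reactants: 21 1,3-diol
Product: 22 (1R,2R,5R)-2-[(2S)-2-(tert-butyldimethylsilyloxy)-3-methylbut-3-en-1-yl]-5-hydroxy-2-methyl-5-(propan-2-yl)cyclopentane-1-carbaldehyde
Conditions: Dess–Martin periodinane, NaHCO3, CH2Cl2, 0 °C
Reagents that add atoms: none
Why: Dess–Martin oxidation converts only the primary alcohol, since the tertiary C4 hydroxyl cannot be oxidised, and the buffered conditions should avoid dehydration or epimerisation at C5 of the β-hydroxy aldehyde.

Step 18
Reactants: 22 β-hydroxy aldehyde
Product: 23 (3R,3aS,7S,8aR)-7-(tert-butyldimethylsilyloxy)-8a-methyl-6-methylidene-3-(propan-2-yl)decahydroazulene-3,4-diol (C6 epimers; azulene C4 = C6)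
Conditions: Me2AlCl (3 equiv), CH2Cl2, −78 → −20 °C
Reagents that add atoms: none
Why: In this type 2 intramolecular carbonyl-ene reaction Me2AlCl takes up the hydroxyl proton and activates the aldehyde, the terminal alkene carbon C7 attacks C6 while a hydrogen of the allylic methyl passes to oxygen, and this should close the seven-membered ring trans-fused (fixed by C1 and C5) with the C8 exocyclic methylene; the C6 configuration is not relied on because steps 19 and 20 reset it.

Step 19
Reactants: 23 bicyclic diol (C6 epimers)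
Product: 24 (3R,3aR,7S,8aR)-7-(tert-butyldimethylsilyloxy)-3-hydroxy-8a-methyl-6-methylidene-3-(propan-2-yl)octahydroazulen-4(1H)-one
Conditions: Dess–Martin periodinane, NaHCO3, CH2Cl2, 0 °C
Reagents that add atoms: none
Why: Dess–Martin oxidation of the secondary C6 alcohol of either epimer should give one ketone under buffered conditions that leave the exocyclic alkene out of conjugation and the C5 ring-fusion centre unchanged.

Step 20
Reactants: 24 β-hydroxy ketone
Product: 25 (3R,3aS,4S,7S,8aR)-7-(tert-butyldimethylsilyloxy)-8a-methyl-6-methylidene-3-(propan-2-yl)decahydroazulene-3,4-diol (6α alcohol)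
Conditions: Me4NBH(OAc)3, MeCN/AcOH, −30 °C
Reagents that add atoms: none
Why: In the Evans–Saksena hydroxyl-directed reduction the β-oriented C4 hydroxyl exchanges an acetate on boron and delivers hydride intramolecularly to the β face of the C6 ketone, which should give the 1,3-anti diol, that is the 6α alcohol.

Step 21
Reactants: 26 vanillic acid
Product: 28 4-(tert-butyldimethylsilyloxy)-3-methoxybenzoic acid, via silyl ester 27 (not isolated)
Conditions: TBSCl (2.5 equiv), imidazole, DMF, rt; then AcOH, THF/H2O, rt
Reagents that add atoms: tert-butyldimethylsilyl chloride, CC(C)(C)[Si](C)(C)Cl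
Why: Silylation of both hydroxyls followed by selective hydrolysis of the much more labile silyl ester should leave the phenol protected as its silyl ether.

Step 22
Reactants: 25 6α alcohol; 28 4-(tert-butyldimethylsilyloxy)-3-methoxybenzoic acid
Product: 29 (3R,3aS,4S,7S,8aR)-7-(tert-butyldimethylsilyloxy)-3-hydroxy-8a-methyl-6-methylidene-3-(propan-2-yl)decahydroazulen-4-yl 4-(tert-butyldimethylsilyloxy)-3-methoxybenzoate
Conditions: DCC, DMAP, CH2Cl2, rt
Reagents that add atoms: none
Why: Steglich esterification (carbodiimide activation and DMAP acyl transfer) should acylate only the secondary C6 hydroxyl with retention, because the tertiary C4 hydroxyl is too hindered and C9 is silylated.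

Step 23
Reactants: 29 bis-silyl ester
Product: 30 target, (3R,3aS,4S,7S,8aR)-3,7-dihydroxy-8a-methyl-6-methylidene-3-(propan-2-yl)decahydroazulen-4-yl 4-hydroxy-3-methoxybenzoate
Conditions: HF·pyridine, pyridine, THF, 0 °C → rt
Reagents that add atoms: none
Why: Fluoride-mediated cleavage of the aryl and the secondary allylic silyl ethers under buffered, non-basic conditions should not hydrolyse or shift the C6 ester and gives the target.

**Compound list**

1 | (S)-citronellol, (S)-3,7-dimethyloct-6-en-1-ol | OCC[C@@H](C)CCC=C(C)C | starting material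
2 | (S)-tert-butyl[(3,7-dimethyloct-6-en-1-yl)oxy]dimethylsilane | CC(C)(C)[Si](C)(C)OCC[C@@H](C)CCC=C(C)C | intermediate
3 | 3-[(3S)-5-(tert-butyldimethylsilyloxy)-3-methylpentyl]-5,5-dimethyl-1,2,4-trioxolane (ozonide of 2) | CC(C)(C)[Si](C)(C)OCC[C@@H](C)CCC1OOC(C)(C)O1 | intermediate
4 | (S)-6-(tert-butyldimethylsilyloxy)-4-methylhexanal | CC(C)(C)[Si](C)(C)OCC[C@@H](C)CCC=O | intermediate
5 | methyl diazoacetate | COC(=O)C=[N+]=[N-] | starting material
6 | methyl (S)-8-(tert-butyldimethylsilyloxy)-6-methyl-3-oxooctanoate | CC(C)(C)[Si](C)(C)OCC[C@@H](C)CCC(=O)CC(=O)OC | intermediate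
7 | methyl (S)-8-(tert-butyldimethylsilyloxy)-2-diazo-6-methyl-3-oxooctanoate | COC(=O)C(=[N+]=[N-])C(=O)CC[C@H](C)CCO[Si](C)(C)C(C)(C)C | intermediate
8 | methyl (1R,5R)-5-[2-(tert-butyldimethylsilyloxy)ethyl]-5-methyl-2-oxocyclopentane-1-carboxylate | COC(=O)[C@@H]1[C@](C)(CCC1=O)CCO[Si](C)(C)C(C)(C)C | intermediate
9 | methyl (R)-5-[2-(tert-butyldimethylsilyloxy)ethyl]-5-methyl-2-(trifluoromethylsulfonyloxy)cyclopent-1-ene-1-carboxylate | COC(=O)C1=C(OS(=O)(=O)C(F)(F)F)CC[C@]1(C)CCO[Si](C)(C)C(C)(C)C | intermediate
10 | isopropylmagnesium chloride | CC(C)[Mg]Cl | starting material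
11 | methyl (R)-5-[2-(tert-butyldimethylsilyloxy)ethyl]-5-methyl-2-(propan-2-yl)cyclopent-1-ene-1-carboxylate | COC(=O)C1=C(C(C)C)CC[C@]1(C)CCO[Si](C)(C)C(C)(C)C | intermediate
12 | methyl (R)-5-(2-hydroxyethyl)-5-methyl-2-(propan-2-yl)cyclopent-1-ene-1-carboxylate | COC(=O)C1=C(C(C)C)CC[C@]1(C)CCO | intermediate
13 | methyl (R)-5-methyl-5-(2-oxoethyl)-2-(propan-2-yl)cyclopent-1-ene-1-carboxylate | COC(=O)C1=C(C(C)C)CC[C@]1(C)CC=O | intermediate
14 | isopropenylmagnesium bromide | CC(=C)[Mg]Br | starting material
15 | methyl (5R)-5-(2-hydroxy-3-methylbut-3-en-1-yl)-5-methyl-2-(propan-2-yl)cyclopent-1-ene-1-carboxylate (both epimers at the carbinol carbon) | COC(=O)C1=C(C(C)C)CC[C@]1(C)CC(O)C(C)=C | intermediate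
16 | methyl (R)-5-methyl-5-(3-methyl-2-oxobut-3-en-1-yl)-2-(propan-2-yl)cyclopent-1-ene-1-carboxylate | COC(=O)C1=C(C(C)C)CC[C@]1(C)CC(=O)C(C)=C | intermediate
17 | methyl (R)-5-[(2S)-2-hydroxy-3-methylbut-3-en-1-yl]-5-methyl-2-(propan-2-yl)cyclopent-1-ene-1-carboxylate | COC(=O)C1=C(C(C)C)CC[C@]1(C)C[C@H](O)C(C)=C | intermediate
18 | methyl (R)-5-[(2S)-2-(tert-butyldimethylsilyloxy)-3-methylbut-3-en-1-yl]-5-methyl-2-(propan-2-yl)cyclopent-1-ene-1-carboxylate | COC(=O)C1=C(C(C)C)CC[C@]1(C)C[C@H](O[Si](C)(C)C(C)(C)C)C(C)=C | intermediate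
19 | [(R)-5-[(2S)-2-(tert-butyldimethylsilyloxy)-3-methylbut-3-en-1-yl]-5-methyl-2-(propan-2-yl)cyclopent-1-en-1-yl]methanol | OCC1=C(C(C)C)CC[C@]1(C)C[C@H](O[Si](C)(C)C(C)(C)C)C(C)=C | intermediate
20 | [(1S,2R,5R)-2-[(2S)-2-(tert-butyldimethylsilyloxy)-3-methylbut-3-en-1-yl]-2-methyl-5-(propan-2-yl)-6-oxabicyclo[3.1.0]hexan-1-yl]methanol (epoxide oxygen cis to the ring methyl) | OC[C@]12O[C@@]1(C(C)C)CC[C@]2(C)C[C@H](O[Si](C)(C)C(C)(C)C)C(C)=C | intermediate
21 | (1R,2S,3R)-3-[(2S)-2-(tert-butyldimethylsilyloxy)-3-methylbut-3-en-1-yl]-2-(hydroxymethyl)-3-methyl-1-(propan-2-yl)cyclopentan-1-ol | OC[C@@H]1[C@](C)(CC[C@@]1(O)C(C)C)C[C@H](O[Si](C)(C)C(C)(C)C)C(C)=C | intermediate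
22 | (1R,2R,5R)-2-[(2S)-2-(tert-butyldimethylsilyloxy)-3-methylbut-3-en-1-yl]-5-hydroxy-2-methyl-5-(propan-2-yl)cyclopentane-1-carbaldehyde | O=C[C@@H]1[C@](C)(CC[C@@]1(O)C(C)C)C[C@H](O[Si](C)(C)C(C)(C)C)C(C)=C | intermediate
23 | (3R,3aS,7S,8aR)-7-(tert-butyldimethylsilyloxy)-8a-methyl-6-methylidene-3-(propan-2-yl)decahydroazulene-3,4-diol (both epimers at azulene C4) | C=C1CC(O)[C@@H]2[C@](C)(CC[C@@]2(O)C(C)C)C[C@@H]1O[Si](C)(C)C(C)(C)C | intermediate
24 | (3R,3aR,7S,8aR)-7-(tert-butyldimethylsilyloxy)-3-hydroxy-8a-methyl-6-methylidene-3-(propan-2-yl)octahydroazulen-4(1H)-one | C=C1CC(=O)[C@@H]2[C@](C)(CC[C@@]2(O)C(C)C)C[C@@H]1O[Si](C)(C)C(C)(C)C | intermediate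
25 | (3R,3aS,4S,7S,8aR)-7-(tert-butyldimethylsilyloxy)-8a-methyl-6-methylidene-3-(propan-2-yl)decahydroazulene-3,4-diol | C=C1C[C@H](O)[C@@H]2[C@](C)(CC[C@@]2(O)C(C)C)C[C@@H]1O[Si](C)(C)C(C)(C)C | intermediate
26 | vanillic acid, 4-hydroxy-3-methoxybenzoic acid | COc1cc(C(=O)O)ccc1O | starting material
27 | tert-butyldimethylsilyl 4-(tert-butyldimethylsilyloxy)-3-methoxybenzoate | COc1cc(C(=O)O[Si](C)(C)C(C)(C)C)ccc1O[Si](C)(C)C(C)(C)C | intermediate
28 | 4-(tert-butyldimethylsilyloxy)-3-methoxybenzoic acid | COc1cc(C(=O)O)ccc1O[Si](C)(C)C(C)(C)C | intermediate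
29 | (3R,3aS,4S,7S,8aR)-7-(tert-butyldimethylsilyloxy)-3-hydroxy-8a-methyl-6-methylidene-3-(propan-2-yl)decahydroazulen-4-yl 4-(tert-butyldimethylsilyloxy)-3-methoxybenzoate | C=C1C[C@H](OC(=O)c2ccc(O[Si](C)(C)C(C)(C)C)c(OC)c2)[C@@H]2[C@](C)(CC[C@@]2(O)C(C)C)C[C@@H]1O[Si](C)(C)C(C)(C)C | intermediate
30 | (3R,3aS,4S,7S,8aR)-3,7-dihydroxy-8a-methyl-6-methylidene-3-(propan-2-yl)decahydroazulen-4-yl 4-hydroxy-3-methoxybenzoate (CNP0330487.1) | C=C1C[C@H](OC(=O)c2ccc(O)c(OC)c2)[C@@H]2[C@](C)(CC[C@@]2(O)C(C)C)C[C@@H]1O | target

**Step count**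

Total: 23 steps. Longest linear sequence: 22 steps (steps 1–20, 22 and 23, from (S)-citronellol); step 21 is a one-step side branch.

**Steps most likely to fail**

Step 16. The intramolecular hydride transfer may be diverted: the fully substituted C5, flanked by quaternary C1, may resist backside attack, so that hydride goes to C4 or the epoxide is not opened. The fallback sets out from 20. Dess–Martin oxidation of the primary alcohol should give the 4β,5β-epoxy aldehyde F1. SmI2 in THF/MeOH at −90 °C then cleaves the C5–O bond by electron transfer from the ketyl, the known reduction of α,β-epoxy carbonyl compounds to aldols, and leaves the C4–O bond and its configuration untouched. C5 becomes enolisable and should settle, on brief exposure to Et3N, as the epimer with the formyl group trans to the isopropyl group and to the C10 arm. The route is rejoined at 22.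

Step 18. The seven-membered ene closure may be outrun by transfer of a methyl group from aluminium to the aldehyde, by dehydration of the β-oxygenated aldehyde to the enal, or by proton loss toward the ring. The fallback sets out from 21. Ene-type allylic chlorination of the isopropenyl group (N-chlorosuccinimide, PhSeCl cat., CH2Cl2) should give the allylic chloride F2, and Dess–Martin oxidation the chloro aldehyde F3. An intramolecular Nozaki–Hiyama allylation (CrCl2, THF, rt) then forms the C6–C7 bond through the allylchromium species and regenerates the exocyclic methylene. The route is rejoined at 23, whose C6 configuration is again set by steps 19 and 20.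

Step 7. The secondary alkylcopper reagent may decompose by β-hydride elimination before it adds, so that the triflate is reduced or returned. The fallback sets out from 9. Suzuki–Miyaura coupling with isopropenylboronic acid pinacol ester (Pd(PPh3)4, K3PO4, dioxane/H2O, 80 °C) should give the dienoate F4. Hydrogenation over RhCl(PPh3)3 (H2, 1 atm, benzene) should saturate only the unhindered 1,1-disubstituted alkene. The route is rejoined at 11.

**Further compounds**

F1 | step 16 | 4β,5β-epoxy aldehyde, (1R,2R,5R)-2-[(2S)-2-(tert-butyldimethylsilyloxy)-3-methylbut-3-en-1-yl]-2-methyl-5-(propan-2-yl)-6-oxabicyclo[3.1.0]hexane-1-carbaldehyde | O=C[C@]12O[C@@]1(C(C)C)CC[C@]2(C)C[C@H](O[Si](C)(C)C(C)(C)C)C(C)=C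
F2 | step 18 | allylic chloride, (1R,2S,3R)-3-[(2S)-2-(tert-butyldimethylsilyloxy)-3-(chloromethyl)but-3-en-1-yl]-2-(hydroxymethyl)-3-methyl-1-(propan-2-yl)cyclopentan-1-ol | OC[C@@H]1[C@](C)(CC[C@@]1(O)C(C)C)C[C@H](O[Si](C)(C)C(C)(C)C)C(CCl)=C
F3 | step 18 | chloro aldehyde, (1R,2R,5R)-2-[(2S)-2-(tert-butyldimethylsilyloxy)-3-(chloromethyl)but-3-en-1-yl]-5-hydroxy-2-methyl-5-(propan-2-yl)cyclopentane-1-carbaldehyde | O=C[C@@H]1[C@](C)(CC[C@@]1(O)C(C)C)C[C@H](O[Si](C)(C)C(C)(C)C)C(CCl)=C
F4 | step 7 | dienoate, methyl (R)-5-[2-(tert-butyldimethylsilyloxy)ethyl]-5-methyl-2-(prop-1-en-2-yl)cyclopent-1-ene-1-carboxylate | COC(=O)C1=C(C(C)=C)CC[C@]1(C)CCO[Si](C)(C)C(C)(C)C
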